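**Retrosynthetic overview**
1. Target 26 comes from an α-phosphono-γ-lactone by Horner–Wadsworth–Emmons methylenation with formaldehyde and acid unmasking of C14 (acetal) and O15 (silyl ether); the isovalerate is put on the free 8-OH late.
2. Key disconnection C7–C11: the lactone ring, C7 and C8 are set in one step by intramolecular SN2 opening of a C7–C8 cis-epoxide by a phosphonoacetate tethered to O6, so the lactone is made last, on the finished carbocycle.
3. The epoxide comes from hydroxyl-directed epoxidation of an all-cis cyclodeca-1(10),4,7-trien-6-ol whose single stereocentre C6 comes from (2R)-but-3-ene-1,2-diol; a Mitsunobu esterification then inverts C6 and brings in the phosphonoacetate.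
4. The ten-membered ring is closed by ring-closing metathesis at C7=C8, a bond that is single in the target. The usual choices (Barbier-type allylation across C6–C7, or closure at one of the two ring alkenes of the target) are not used.
5. The acyclic tetraene comes from two E-selective Wittig reactions of formyl-stabilised ylides (C1=C10, C4=C5). Ring order: carbocycle, then oxirane (temporary), then γ-lactone.

Assumption: 1, 2, 5, 11, 16, 21 and 23 (and, for the fallbacks, (2S)-but-3-ene-1,2-diol and monoallyl malonate) are catalogue chemicals; atom labels C1–C15 are those of the target (ring C1–C10, lactone C11–C13, C14 on C10, C15 on C4).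

**Route**

Step 1
Reactants: 1 (but-3-en-1-yl)triphenylphosphonium bromide; 2 ethyl formate
Product: 4 2-(triphenyl-λ5-phosphanylidene)pent-4-enal, via (but-3-en-1-ylidene)triphenyl-λ5-phosphane 3 (not isolated)
Conditions: KOtBu (2 equiv), THF, −78 → 0 °C; then HCO2Et, 0 °C → rt
Reagents that add atoms: none
Why: Deprotonation gives the non-stabilised ylide 3, and its C-acylation by the formate ester (acylation of a phosphorus ylide, then loss of the now acidic α-proton) gives the stable formyl ylide; no stereocentre is formed.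

Step 2
Reactants: 4 2-(triphenyl-λ5-phosphanylidene)pent-4-enal; 5 4-chlorobutanal
Product: 6 (2E)-6-chloro-2-(prop-2-en-1-yl)hex-2-enal
Conditions: toluene, 80 °C
Reagents that add atoms: none
Why: Wittig olefination with an α-substituted formyl-stabilised ylide is under thermodynamic control and gives the (E)-2-substituted enal (C2 trans to CHO, hence C2 cis to C9), which is the geometry of the ring-cis C1=C10 alkene.

Step 3
Reactants: 6 (2E)-6-chloro-2-(prop-2-en-1-yl)hex-2-enal
Product: 7 (4E)-8-chloro-4-(dimethoxymethyl)octa-1,4-diene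
Conditions: HC(OMe)3 (5 equiv), PPTS (cat.), rt
Reagents that add atoms: trimethyl orthoformate, COC(OC)OC
Why: Acid-catalysed acetalisation with the orthoester masks the C14 enal for the basic steps and for the later Luche reduction without touching the alkene geometry.

Step 4
Reactants: 7 (4E)-8-chloro-4-(dimethoxymethyl)octa-1,4-diene
Product: 8 [(4E)-5-(dimethoxymethyl)octa-4,7-dien-1-yl]triphenylphosphonium iodide
Conditions: PPh3, NaI, MeCN, reflux
Reagents that add atoms: triphenylphosphine, c1ccc(cc1)P(c1ccccc1)c1ccccc1; sodium iodide, [Na+].[I-]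
Why: In situ Finkelstein exchange followed by SN2 quaternisation of triphenylphosphine at the primary carbon C4 gives the phosphonium salt under neutral conditions that leave the acetal intact.

Step 5
Reactants: 8 [(4E)-5-(dimethoxymethyl)octa-4,7-dien-1-yl]triphenylphosphonium iodide; 2 ethyl formate
Product: 10 (5E)-6-(dimethoxymethyl)-2-(triphenyl-λ5-phosphanylidene)nona-5,8-dienal, via [(4E)-5-(dimethoxymethyl)octa-4,7-dien-1-ylidene]triphenyl-λ5-phosphane 9 (not isolated)
Conditions: KOtBu (2 equiv), THF, −78 → 0 °C; then HCO2Et, 0 °C → rt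
Reagents that add atoms: none
Why: The same ylide formation and C-formylation as in step 1 turn C4 into a formyl-stabilised ylide carbon and bring in C15 at the aldehyde level.

Step 6
Reactants: 11 (2R)-but-3-ene-1,2-diol; 10 (5E)-6-(dimethoxymethyl)-2-(triphenyl-λ5-phosphanylidene)nona-5,8-dienal
Product: 13 (2E,4R)-2-[(3E)-4-(dimethoxymethyl)hepta-3,6-dien-1-yl]-4-hydroxyhexa-2,5-dienal, via (2R)-2-hydroxybut-3-enal 12 (not isolated)
Conditions: PhI(OAc)2 (1.1 equiv), TEMPO (10 mol%), CH2Cl2, 0 °C → rt; then 10, 40 °C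
Reagents that add atoms: none
Why: The oxoammonium (TEMPO) oxidation is selective for the primary hydroxyl and the α-hydroxy aldehyde is trapped as it forms by the stabilised ylide in an E-selective Wittig reaction (one-pot oxidation–Wittig olefination), which puts C6 trans to CHO across C4=C5 while the C6 stereocentre is carried over from the chiral pool.

Step 7
Reactants: 13 (2E,4R)-2-[(3E)-4-(dimethoxymethyl)hepta-3,6-dien-1-yl]-4-hydroxyhexa-2,5-dienal
Product: 14 (6R)-10-(dimethoxymethyl)-6-hydroxycyclodeca-1(10),4,7-triene-4-carbaldehyde (all three ring alkenes cis in the ring)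
Conditions: second-generation Grubbs catalyst (H2IMes)(PCy3)Cl2Ru=CHPh (10 mol%), 1,4-benzoquinone (20 mol%), toluene (1 mM), 60 °C
Reagents that add atoms: none
Why: Ring-closing metathesis joins the only two monosubstituted alkenes (the trisubstituted alkenes bearing the formyl and acetal groups are spectators), ethene loss drives it, and a ten-membered ring that already holds two cis ring alkenes can take the new C7=C8 bond only as cis.

Step 8
Reactants: 14 (6R)-10-(dimethoxymethyl)-6-hydroxycyclodeca-1(10),4,7-triene-4-carbaldehyde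
Product: 15 (6S,7S,8R)-10-(dimethoxymethyl)-7,8-epoxy-6-hydroxycyclodeca-1(10),4-diene-4-carbaldehyde (cis-epoxide on the same ring face as the 6-OH)
Conditions: VO(acac)2 (5 mol%), t-BuOOH (1.5 equiv, decane), CH2Cl2, 0 °C → rt
Reagents that add atoms: tert-butyl hydroperoxide, CC(C)(C)OO
Why: Vanadium-catalysed hydroxyl-directed epoxidation delivers oxygen from the vanadium alkoxide to the face of the neighbouring cis alkene on which the hydroxyl sits (syn epoxy alcohol, as with cyclic allylic alcohols up to medium rings), which sets C7 and C8 from C6, while the enal alkene C4=C5 is too electron-poor and C1=C10 is not allylic to the hydroxyl.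

Step 9
Reactants: 15 (6S,7S,8R)-10-(dimethoxymethyl)-7,8-epoxy-6-hydroxycyclodeca-1(10),4-diene-4-carbaldehyde; 16 2-(diethoxyphosphoryl)acetic acid
Product: 17 (6R,7R,8R)-10-(dimethoxymethyl)-7,8-epoxy-4-formylcyclodeca-1(10),4-dien-6-yl 2-(diethoxyphosphoryl)acetate (ester oxygen on the ring face opposite to the epoxide)
Conditions: PPh3, DIAD, THF, 0 °C → rt
Reagents that add atoms: none
Why: Mitsunobu esterification inverts C6 by SN2 displacement of the alkoxyphosphonium ion, so the phosphonoacetate arrives on the face opposite to the epoxide oxygen, as the backside opening in step 12 requires.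

Step 10
Reactants: 17 (6R,7R,8R)-10-(dimethoxymethyl)-7,8-epoxy-4-formylcyclodeca-1(10),4-dien-6-yl 2-(diethoxyphosphoryl)acetate
Product: 18 (6R,7R,8R)-10-(dimethoxymethyl)-7,8-epoxy-4-(hydroxymethyl)cyclodeca-1(10),4-dien-6-yl 2-(diethoxyphosphoryl)acetate
Conditions: NaBH4, CeCl3·7H2O, MeOH, −78 °C
Reagents that add atoms: none
Why: Luche reduction is 1,2-selective and aldehyde-selective, so the C15 enal becomes the allylic alcohol while ester, epoxide, acetal and phosphonate stay.

Step 11
Reactants: 18 (6R,7R,8R)-10-(dimethoxymethyl)-7,8-epoxy-4-(hydroxymethyl)cyclodeca-1(10),4-dien-6-yl 2-(diethoxyphosphoryl)acetate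
Product: 19 (6R,7R,8R)-4-[(tert-butyldimethylsilyloxy)methyl]-10-(dimethoxymethyl)-7,8-epoxycyclodeca-1(10),4-dien-6-yl 2-(diethoxyphosphoryl)acetate
Conditions: TBSCl, imidazole, CH2Cl2, 0 °C
Reagents that add atoms: tert-butyl(chloro)dimethylsilane, CC(C)(C)[Si](C)(C)Cl
Why: Silylation of the only free (primary, allylic) hydroxyl keeps O15 out of the base step and out of the later acylation.

Step 12
Reactants: 19 (6R,7R,8R)-4-[(tert-butyldimethylsilyloxy)methyl]-10-(dimethoxymethyl)-7,8-epoxycyclodeca-1(10),4-dien-6-yl 2-(diethoxyphosphoryl)acetate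
Product: 20 (6R,7S,8R)-hydroxy lactone: γ-lactone O6–C12(=O)–C11H[P(O)(OEt)2]–C7 cis-fused to the ten-membered ring, free 8-OH, 10-CH(OMe)2, 4-CH2OTBS, C11 epimers
Conditions: LiN(SiMe3)2 (1.05 equiv), THF (5 mM), −78 → 40 °C; aq. NH4Cl
Reagents that add atoms: none
Why: Proposed new method: deprotonation gives the phosphonate-stabilised carbanion, which the O6 tether holds on the face opposite to the epoxide oxygen so that it attacks C7 backside in a 5-exo-tet SN2 opening (inversion at C7 gives the cis-fused γ-lactone, C8 keeps its oxygen and configuration), and the released C8 alkoxide is quenched internally by the more acidic phosphonolactone C–H so that neither translactonisation nor phosphoryl transfer follows; the closest known reactions are the intermolecular opening of epoxides by phosphonoacetate anions to α-phosphono-γ-lactones and intramolecular epoxide alkylations by malonate or sulfone anions.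

Step 13
Reactants: 20 (6R,7S,8R)-hydroxy lactone; 21 3-methylbutanoic acid
Product: 22 (6R,7S,8R)-8-O-(3-methylbutanoyl) ester of 20
Conditions: DCC, DMAP (0.3 equiv), CH2Cl2, rt
Reagents that add atoms: none
Why: Steglich esterification (carbodiimide activation, DMAP acyl transfer) acylates the only free hydroxyl with retention at C8.

Step 14
Reactants: 22 (6R,7S,8R)-8-O-(3-methylbutanoyl) ester of 20; 23 formaldehyde
Product: 24 (6R,7S,8R)-15-(tert-butyldimethylsilyloxy)-14,14-dimethoxy-8-(3-methylbutanoyloxy)germacra-1(10),4,11(13)-trien-6,12-olide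
Conditions: K2CO3, aq. HCHO (37%), THF, 0 °C
Reagents that add atoms: none
Why: Horner–Wadsworth–Emmons olefination of the α-phosphono lactone with formaldehyde gives the α-methylene lactone and removes the undefined C11 centre under carbonate conditions mild enough for the isovalerate.

Step 15
Reactants: 24 (6R,7S,8R)-15-(tert-butyldimethylsilyloxy)-14,14-dimethoxy-8-(3-methylbutanoyloxy)germacra-1(10),4,11(13)-trien-6,12-olide
Product: 26 (6R,7S,8R)-15-hydroxy-8-(3-methylbutanoyloxy)-14-oxogermacra-1(10),4,11(13)-trien-6,12-olide (the target), via 15-O-silyl 14-aldehyde 25 (not isolated)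
Conditions: HCl (1 M aq.), THF, 0 °C → rt
Reagents that add atoms: water, O
Why: Dilute aqueous acid hydrolyses the allylic dimethyl acetal to the C14 enal (geometry fixed since step 2) and then cleaves the primary silyl ether, leaving lactone, ester and the three stereocentres untouched.

**Compound list**
1 | (but-3-en-1-yl)triphenylphosphonium bromide | C=CCC[P+](c1ccccc1)(c1ccccc1)c1ccccc1.[Br-] | starting material
2 | ethyl formate | CCOC=O | starting material
3 | (but-3-en-1-ylidene)triphenyl-λ5-phosphane | C=CCC=P(c1ccccc1)(c1ccccc1)c1ccccc1 | intermediate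
4 | 2-(triphenyl-λ5-phosphanylidene)pent-4-enal | O=CC(CC=C)=P(c1ccccc1)(c1ccccc1)c1ccccc1 | intermediate
5 | 4-chlorobutanal | O=CCCCCl | starting material
6 | (2E)-6-chloro-2-(prop-2-en-1-yl)hex-2-enal | O=C/C(CC=C)=C/CCCCl | intermediate
7 | (4E)-8-chloro-4-(dimethoxymethyl)octa-1,4-diene | COC(OC)/C(CC=C)=C/CCCCl | intermediate
8 | [(4E)-5-(dimethoxymethyl)octa-4,7-dien-1-yl]triphenylphosphonium iodide | COC(OC)/C(CC=C)=C/CCC[P+](c1ccccc1)(c1ccccc1)c1ccccc1.[I-] | intermediate
9 | [(4E)-5-(dimethoxymethyl)octa-4,7-dien-1-ylidene]triphenyl-λ5-phosphane | COC(OC)/C(CC=C)=C/CCC=P(c1ccccc1)(c1ccccc1)c1ccccc1 | intermediate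
10 | (5E)-6-(dimethoxymethyl)-2-(triphenyl-λ5-phosphanylidene)nona-5,8-dienal | COC(OC)/C(CC=C)=C/CCC(C=O)=P(c1ccccc1)(c1ccccc1)c1ccccc1 | intermediate
11 | (2R)-but-3-ene-1,2-diol | O[C@H](C=C)CO | starting material
12 | (2R)-2-hydroxybut-3-enal | O[C@H](C=C)C=O | intermediate
13 | (2E,4R)-2-[(3E)-4-(dimethoxymethyl)hepta-3,6-dien-1-yl]-4-hydroxyhexa-2,5-dienal | O=C/C(CC/C=C(/C(OC)OC)CC=C)=C/[C@H](O)C=C | intermediate
14 | (6R)-10-(dimethoxymethyl)-6-hydroxycyclodeca-1(10),4,7-triene-4-carbaldehyde, ring alkenes all cis in the ring | O[C@H]1/C=C(/C=O)CC/C=C(/C(OC)OC)C/C=C\1 | intermediate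
15 | (6S,7S,8R)-10-(dimethoxymethyl)-7,8-epoxy-6-hydroxycyclodeca-1(10),4-diene-4-carbaldehyde, epoxide syn to 6-OH | O[C@H]1/C=C(/C=O)CC/C=C(/C(OC)OC)C[C@H]2O[C@@H]12 | intermediate
16 | 2-(diethoxyphosphoryl)acetic acid | CCOP(=O)(OCC)CC(=O)O | starting material
17 | (6R,7R,8R)-10-(dimethoxymethyl)-7,8-epoxy-4-formylcyclodeca-1(10),4-dien-6-yl 2-(diethoxyphosphoryl)acetate, ester oxygen anti to epoxide | CCOP(=O)(OCC)CC(=O)O[C@@H]1/C=C(/C=O)CC/C=C(/C(OC)OC)C[C@H]2O[C@@H]12 | intermediate
18 | (6R,7R,8R)-10-(dimethoxymethyl)-7,8-epoxy-4-(hydroxymethyl)cyclodeca-1(10),4-dien-6-yl 2-(diethoxyphosphoryl)acetate | CCOP(=O)(OCC)CC(=O)O[C@@H]1/C=C(/CO)CC/C=C(/C(OC)OC)C[C@H]2O[C@@H]12 | intermediate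
19 | (6R,7R,8R)-4-[(tert-butyldimethylsilyloxy)methyl]-10-(dimethoxymethyl)-7,8-epoxycyclodeca-1(10),4-dien-6-yl 2-(diethoxyphosphoryl)acetate | CCOP(=O)(OCC)CC(=O)O[C@@H]1/C=C(/CO[Si](C)(C)C(C)(C)C)CC/C=C(/C(OC)OC)C[C@H]2O[C@@H]12 | intermediate
20 | (6R,7S,8R)-hydroxy lactone: cis-fused γ-lactone O6–C12(=O)–C11H[P(O)(OEt)2]–C7, 8-OH, 10-CH(OMe)2, 4-CH2OTBS, C11 epimers | CCOP(=O)(OCC)C1C(=O)O[C@@H]2/C=C(/CO[Si](C)(C)C(C)(C)C)CC/C=C(/C(OC)OC)C[C@@H](O)[C@H]12 | intermediate
21 | 3-methylbutanoic acid | CC(C)CC(=O)O | starting material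
22 | (6R,7S,8R)-8-O-(3-methylbutanoyl) ester of 20 | CCOP(=O)(OCC)C1C(=O)O[C@@H]2/C=C(/CO[Si](C)(C)C(C)(C)C)CC/C=C(/C(OC)OC)C[C@@H](OC(=O)CC(C)C)[C@H]12 | intermediate
23 | formaldehyde | C=O | starting material
24 | (6R,7S,8R)-15-(tert-butyldimethylsilyloxy)-14,14-dimethoxy-8-(3-methylbutanoyloxy)germacra-1(10),4,11(13)-trien-6,12-olide | C=C1C(=O)O[C@@H]2/C=C(/CO[Si](C)(C)C(C)(C)C)CC/C=C(/C(OC)OC)C[C@@H](OC(=O)CC(C)C)[C@H]12 | intermediate
25 | (6R,7S,8R)-15-(tert-butyldimethylsilyloxy)-8-(3-methylbutanoyloxy)-14-oxogermacra-1(10),4,11(13)-trien-6,12-olide | C=C1C(=O)O[C@@H]2/C=C(/CO[Si](C)(C)C(C)(C)C)CC/C=C(/C=O)C[C@@H](OC(=O)CC(C)C)[C@H]12 | intermediate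
26 | (6R,7S,8R)-15-hydroxy-8-(3-methylbutanoyloxy)-14-oxogermacra-1(10),4,11(13)-trien-6,12-olide, both ring alkenes cis in the ring, lactone cis-fused | C=C1C(=O)O[C@@H]2/C=C(/CO)CC/C=C(/C=O)C[C@@H](OC(=O)CC(C)C)[C@H]12 | target

**Step count**
Total steps: 15. Longest linear sequence: 15 steps (1 → 26); all other inputs are purchased.

**Three steps most likely to fail**

Step 7 (metathesis closure of a ten-membered triene). The risks are oligomerisation and ruthenium-hydride isomerisation of the doubly allylic carbinol or of the skipped diene. The fallback sets out from 13 and comes back at 14, and it takes the free carbinol out of the ring-closing substrate. Silylation of 13 (Et3SiCl, imidazole, CH2Cl2) gives (2E,4R)-2-[(3E)-4-(dimethoxymethyl)hepta-3,6-dien-1-yl]-4-(triethylsilyloxy)hexa-2,5-dienal F1. In F1 the catalyst can load only on the allyl terminus and no ruthenium alkoxide or hydride can form at C6. Ring closure with the second-generation Hoveyda–Grubbs catalyst (H2IMes)Cl2Ru(=CH-C6H4-2-OiPr) in toluene at 1 mM and 80 °C gives (6R)-10-(dimethoxymethyl)-6-(triethylsilyloxy)cyclodeca-1(10),4,7-triene-4-carbaldehyde F2, and HF·pyridine in THF returns 14.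

Step 8 (face selectivity of the directed epoxidation on the ten-membered ring; the anti epoxy alcohol or a mixture may form). The fallback sets out from 10 and comes back at 17, and it reaches the same ester with retention instead of inversion at C6. Ylide 10 is combined with (2S)-but-3-ene-1,2-diol (the enantiomer of 11) under the conditions of step 6 to give (2E,4S)-2-[(3E)-4-(dimethoxymethyl)hepta-3,6-dien-1-yl]-4-hydroxyhexa-2,5-dienal F3. Ring closure as in step 7 gives (6S)-10-(dimethoxymethyl)-6-hydroxycyclodeca-1(10),4,7-triene-4-carbaldehyde F4. Peracid epoxidation (mCPBA, NaHCO3, CH2Cl2, 0 °C) delivers oxygen anti to the hydroxyl in medium-ring cis-cycloalkenols, the same sense as the threo preference of acyclic Z-allylic alcohols, and gives (6R,7S,8R)-10-(dimethoxymethyl)-7,8-epoxy-6-hydroxycyclodeca-1(10),4-diene-4-carbaldehyde F5. Steglich esterification of F5 with 16 (DCC, DMAP, retention at C6) gives 17.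

Step 12 (the tethered phosphonate carbanion may fail to open the epoxide, or may open it 6-endo). The fallback sets out from 15 and comes back at 24; it uses a softer malonate nucleophile and a decarboxylative methylenation. Mitsunobu esterification of 15 with monoallyl malonate (PPh3, DIAD) gives (6R,7R,8R)-10-(dimethoxymethyl)-7,8-epoxy-4-formylcyclodeca-1(10),4-dien-6-yl prop-2-en-1-yl propanedioate F6. Luche reduction gives the 4-(hydroxymethyl) malonate F7, and TBSCl/imidazole gives the 4-[(tert-butyldimethylsilyloxy)methyl] malonate F8. NaH in THF closes the ring by intramolecular epoxide alkylation of the malonate anion to the cis-fused α-(allyloxycarbonyl)-γ-lactone with free 8-OH F9. Steglich acylation with 21 gives the 8-O-(3-methylbutanoyl) α-(allyloxycarbonyl) lactone F10. Pd(PPh3)4 and morpholine remove the allyl group to give the α-carboxy lactone F11, which is treated without isolation with aqueous HCHO and Et2NH, then NaOAc/AcOH (decarboxylative Mannich methylenation), to give 24.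

Further compounds
F1 | step 7 | (2E,4R)-2-[(3E)-4-(dimethoxymethyl)hepta-3,6-dien-1-yl]-4-(triethylsilyloxy)hexa-2,5-dienal | O=C/C(CC/C=C(/C(OC)OC)CC=C)=C/[C@H](O[Si](CC)(CC)CC)C=C
F2 | step 7 | (6R)-10-(dimethoxymethyl)-6-(triethylsilyloxy)cyclodeca-1(10),4,7-triene-4-carbaldehyde | CC[Si](CC)(CC)O[C@H]1/C=C(/C=O)CC/C=C(/C(OC)OC)C/C=C\1
F3 | step 8 | (2E,4S)-2-[(3E)-4-(dimethoxymethyl)hepta-3,6-dien-1-yl]-4-hydroxyhexa-2,5-dienal | O=C/C(CC/C=C(/C(OC)OC)CC=C)=C/[C@@H](O)C=C
F4 | step 8 | (6S)-10-(dimethoxymethyl)-6-hydroxycyclodeca-1(10),4,7-triene-4-carbaldehyde | O[C@@H]1/C=C(/C=O)CC/C=C(/C(OC)OC)C/C=C\1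
F5 | step 8 | (6R,7S,8R)-10-(dimethoxymethyl)-7,8-epoxy-6-hydroxycyclodeca-1(10),4-diene-4-carbaldehyde, epoxide anti to 6-OH | O[C@@H]1/C=C(/C=O)CC/C=C(/C(OC)OC)C[C@H]2O[C@@H]12
F6 | step 12 | (6R,7R,8R)-10-(dimethoxymethyl)-7,8-epoxy-4-formylcyclodeca-1(10),4-dien-6-yl prop-2-en-1-yl propanedioate | C=CCOC(=O)CC(=O)O[C@@H]1/C=C(/C=O)CC/C=C(/C(OC)OC)C[C@H]2O[C@@H]12
F7 | step 12 | (6R,7R,8R)-10-(dimethoxymethyl)-7,8-epoxy-4-(hydroxymethyl)cyclodeca-1(10),4-dien-6-yl prop-2-en-1-yl propanedioate | C=CCOC(=O)CC(=O)O[C@@H]1/C=C(/CO)CC/C=C(/C(OC)OC)C[C@H]2O[C@@H]12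
F8 | step 12 | (6R,7R,8R)-4-[(tert-butyldimethylsilyloxy)methyl]-10-(dimethoxymethyl)-7,8-epoxycyclodeca-1(10),4-dien-6-yl prop-2-en-1-yl propanedioate | C=CCOC(=O)CC(=O)O[C@@H]1/C=C(/CO[Si](C)(C)C(C)(C)C)CC/C=C(/C(OC)OC)C[C@H]2O[C@@H]12
F9 | step 12 | (6R,7S,8R)-cis-fused α-(allyloxycarbonyl)-γ-lactone with free 8-OH, 10-CH(OMe)2, 4-CH2OTBS, C11 epimers | C=CCOC(=O)C1C(=O)O[C@@H]2/C=C(/CO[Si](C)(C)C(C)(C)C)CC/C=C(/C(OC)OC)C[C@@H](O)[C@H]12
F10 | step 12 | (6R,7S,8R)-8-O-(3-methylbutanoyl) ester of F9 | C=CCOC(=O)C1C(=O)O[C@@H]2/C=C(/CO[Si](C)(C)C(C)(C)C)CC/C=C(/C(OC)OC)C[C@@H](OC(=O)CC(C)C)[C@H]12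
F11 | step 12 | (6R,7S,8R)-α-carboxy lactone from F10 | OC(=O)C1C(=O)O[C@@H]2/C=C(/CO[Si](C)(C)C(C)(C)C)CC/C=C(/C(OC)OC)C[C@@H](OC(=O)CC(C)C)[C@H]12
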